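## Structural features

The target is a 1-methylcyclohexene (C1 methyl-bearing, C1=C2, then C3 to C6) whose three contiguous sp3 carbons each carry an aromatic unit. C3 (S) is bonded to C8 of a (2S)-flavanone, C4 (R) to the carbonyl of a 2,4-dihydroxy-3-prenylbenzoyl group, and C5 (S) to a 2,4-dihydroxyphenyl ring. The C3 and C4 substituents are cis, those on C4 and C5 trans, and the fourth stereocentre, flavanone C2, is remote from the ring. Flavanone C8 lies between O1 and the 7-oxygen, so C3 is benzylic to a 2,6-dioxygenated ring and every bond made at C3 or C4 is congested. Fragile elements are the seven phenols, the prenyl group between two phenols (acid closes it to a chroman), the flavanone (base opens it to the chalcone and scrambles C2), the C4 hydrogen α to the aryl ketone, and the ketone itself, which sits between two ortho-hydroxyaryl groups and can ketalise under acid. The real difficulty is to fix the cis,trans triad C3–C4–C5 in the absolute sense, independently of flavanone C2. The key step exploits three facts: C5 is benzylic to a ring with an ortho hydroxyl and a para oxygen (an ortho-quinone methide carbon), C4 is α to the ketone carbon (an enamine carbon), and the ketone carbon can be held as a lactol bound to that same ortho oxygen, so that C4–C5 and an O–C bond close a chroman ring. The remaining C1=C2 alkene, between a vinyl arm on C3 and a methallyl arm on C5, is then a metathesis retron.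

## Logic of the disconnections

36 ⇒ 35. Six phenolic O–CH2 acetal bonds are cut. Seven free phenols cannot pass organolithium, hydride and metal-catalysed steps, and the acetal ether is the one group that survives all of them; the seventh phenol of 35 is free because it is released unprotected when the lactone is opened. The forward step needs an acid mild enough to leave the prenyl group, the flavanone and the ketone between its two phenols alone.

35 ⇒ 34 ⇒ 33. The flavanone carbonyl is traced back to the cis carbinol and its silyl ether. A free flavanone would be attacked by 32 and opened by base, whereas in the reduced form C2 cannot epimerise. The forward steps need a desilylation that does not epimerise C4 and an oxidant that takes only the activated benzylic carbinol.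

33 ⇒ 26 + 31 (through 32). The aryl–carbonyl bond at the C4 ketone is cut. The prenylated ring is the only fragment whose alkene would disturb the metathesis, so it enters after ring closure; the lactone of 26 transfers its acyl group once and frees the C5-ring phenol. Twelve carbons are removed and a compact tricycle remains. The forward step must stop at single addition and must not enolise C4.

26 ⇒ 25. The C1=C2 double bond is cut. The carbocycle then reduces to two alkene arms on an open C3–C4–C5 chain held by the dihydrocoumarin. The forward ring closure must form a trisubstituted alkene beside the hindered C3 and a trans ring fusion.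

25 ⇒ 24. Only the oxidation level of the future ketone carbon changes. The lactol is what the key step delivers, and the oxidation must be non-acidic.

24 ⇒ 17 + 22 (through 23). The C4–C5 bond and the ring O–C(lactol) bond are cut. This separates the molecule into its two halves at the point where C5 is an electrophilic methide carbon and C4 a nucleophilic enamine carbon. The methide precursor is 22 and not 21 itself: 23 carries α-hydrogens and would slip to a conjugated diene under acid, and acid also endangers the benzylic silyl ether and the acetals of 17. Base-triggered loss of sulfinate from 22 releases 23 slowly under conditions that 17 tolerates. The forward step needs the (R)-configured amine to control the enamine face in the presence of the C3 centre of 17, and a trans approach of 23.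

22 ⇒ 21 ⇒ 18 + 19 (through 20) ⇒ 1. The C–S bond, the C5–C6 bond and one acetal bond are cut. This leads to a commercial aldehyde and a commercial allyl chloride. The carbinol centre of 21 need not be controlled because it is lost in 23.

17 ⇒ 16 ⇒ 15 ⇒ 13 + 14. The C3–C4 bond is cut at the allylic position, with 14 serving as a two-carbon aldehyde-enolate equivalent after loss of one ester. The iridium catalyst must give the branched isomer and the C3 configuration at a carbon bonded to a 2,6-dioxygenated ring, against any bias from the flavan centres.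

13 ⇒ 12 ⇒ 11 ⇒ 9 + 10. The bond between flavan C8 and the side chain is cut (Heck). The carbon–iodine bond of 9 is the only handle that can be placed regioselectively between the two ring oxygens at the outset. The forward coupling must tolerate a doubly ortho-substituted iodide.

9 ⇒ 8 ⇒ 7. This is a stereochemical disconnection. One catalytic reduction of the racemic ketone sets both flavan centres and delivers the masked oxidation level the route needs. The price is the half-conversion ceiling of a kinetic resolution, paid on a small early intermediate.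

7 ⇒ 6 ⇒ 5 + 2. The O1–C2 bond and the enone Cα=Cβ bond are cut, which is the standard chalcone route to a flavanone. The ring closure is an equilibrium and needs mild base.

5 ⇒ 4 ⇒ 3, and 2 ⇒ 1. A carbon–iodine bond and acetal bonds are cut. The forward iodination must go between the two hydroxyls, and the mono-protection of 4 must spare the chelated hydroxyl.

31 ⇒ 28 + 29 (through 30) ⇒ 27. The aryl–prenyl bond is cut between the two acetal oxygens, where deprotonation is directed twice. The bromine must survive the metalation and serve later for the exchange to 32.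

## Other disconnections considered

Alternative 1: The cut runs through C4–C5 and C1–C6, and later through the bridging C1–O bond. Forward, 6-methyl-4-(flavanon-8-yl)-2-pyrone A2 and 2,4-bis(methoxymethoxy)styrene A3 would combine in an inverse-demand [4+2] cycloaddition under high pressure to the bridged lactone A1. The allylic C1–O bond would then be opened reductively with shift of the double bond from C2=C3 to C1=C2, and the C4 carboxylate turned into the aryl ketone.
- In its favour: two skeletal bonds and the carbocycle arise in one intermolecular step from two flat partners, so on convergence and step economy it is the better plan. The endo mode gives the C4/C5 trans pair, and the polarity of both partners (styrene terminus to pyrone C6) fixes the regiochemistry. C4 arrives at the acid oxidation level, so the later aryl transfer is an equal problem in both plans.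
- Against it here: C3 is an alkene carbon in A1, so the centre that defines the cis,trans series would be created only in the reductive transposition, where nothing directs hydrogen to the face trans to the carboxylate. Nothing controls the absolute sense either, because the only stereocentre of A2 is the remote flavanone C2, so two diastereomers are to be expected without a chiral catalyst. Bridged pyrone adducts lose carbon dioxide by cycloreversion on heating, the electron-rich A3 polymerises easily, and the open flavanone of A2 is exposed to the reducing step.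
- Comparison: both plans use the same polarity at C5. The chosen plan sets C3, C4 and C5 one after another under catalyst control and closes the ring afterwards; it is longer and stereochemically more secure.

Alternative 2: The cut is the C3–C4 bond. Forward, the silyl ketene acetal of the 4-aryl-6-methyl-6-styryl δ-lactone A5 would undergo a [3,3] shift through the boat that the lactone ring enforces, breaking C1–O and giving the cyclohexene acid A4.
- In its favour: the step is intramolecular and closes the ring while setting C3 and C4 together. The E-styryl group leads to 3,4-cis and an aryl cis to the styryl group in A5 leads to 4,5-trans, so stereochemical transfer is at least as reliable as the double stereodifferentiation the chosen key step faces; on that point it is the equal or the better. The acid A4 then needs the same aryl transfer as the chosen plan.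
- Against it here: A5 carries a tertiary allylic C–O stereocentre (methyl, styryl) that must be made enantiopure and cis to the C4 aryl, only to be destroyed in the rearrangement. Enolisation of a lactone with a tertiary allylic carboxylate invites ionisation or elimination. The bond-forming styryl carbon carries the 2,6-dioxygenated flavan and is the most hindered position of the molecule. The acid must still be activated and coupled, so the step count is not lower.
- Comparison: the stereochemical effort moves from a catalytic C–C bond formation to the construction of a quaternary centre; convergence is similar, and the chosen plan keeps every stereocentre it makes.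

Alternative 3: The cut is flavanone O1–C2. Forward, the 2′-hydroxychalcone A7, already carrying the finished cyclohexene, would close under a cinchona-derived amine–thiourea to A6. A6 carries six methoxymethyl groups and one free chelated phenol, so it is the hexa-MOM ether of the target, not a penta-MOM ether.
- In its favour: it follows biosynthesis and keeps the base-labile flavanone out of the whole synthesis. It needs no silyl mask, no reduction–oxidation pair and no kinetic resolution, so for the flavanone part it is shorter than the chosen plan and avoids its half-conversion loss; on these points it is better.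
- Against it here: enantioselective oxa-Michael closures are dependable mainly for chalcones activated by an extra α-acceptor. An unactivated chalcone with a 2,4-dioxygenated ring B closes slowly and reversibly, so selectivity drifts toward the equilibrium mixture. The attacking phenol is flanked by the bulky cyclohexenyl group, three resident stereocentres make the closure a matched or mismatched case, a second chelated phenol and ketone compete for the catalyst, and C2 epimers of this size would be hard to part. The cut also leaves the construction of the C3–C4–C5 triad unsolved.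
- Comparison: the chosen plan settles flavanone C2 at step 6 on a small molecule where the unwanted enantiomer is removed cleanly, at the cost of three masking steps; the alternative defers the same problem to the most valuable intermediate.

Key step: step 17

Remarks. Fl = (2S,4S)-4-(tert-butyldimethylsilyloxy)-7-(methoxymethoxy)-2-[2,4-bis(methoxymethoxy)phenyl]chroman-8-yl; MOM = methoxymethyl; cyclohexene locants C1–C6 as in the first section.
Assumption: the sense of induction of the three chiral catalysts (steps 6, 11 and 17) is taken over from the parent substrate classes (aryl ketones, aryl-substituted allyl carbonates, linear aldehydes).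

## Route

Step 1
Reactants: 1 2,4-dihydroxybenzaldehyde
Product: 2 2,4-bis(methoxymethoxy)benzaldehyde
Conditions: NaH (2.4 equiv), MOMCl (2.4 equiv), DMF, 0 °C → rt
Reagents that add atoms: chloromethyl methyl ether (MOMCl), COCCl
Why: O-alkylation of both phenoxides (Williamson type); the strong base is needed because the 2-hydroxyl is hydrogen-bonded to the aldehyde.

Step 2
Reactants: 3 2,4-dihydroxyacetophenone
Product: 4 1-(2,4-dihydroxy-3-iodophenyl)ethanone
Conditions: I2 (0.4 equiv), HIO3 (0.2 equiv), EtOH/H2O, 40 °C
Reagents that add atoms: iodine, [I][I]; iodic acid, OI(=O)=O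
Why: Electrophilic aromatic iodination at the position between the two hydroxyls, which is activated twice; iodic acid reoxidises iodide so that no excess iodine is present and di-iodination is limited.

Step 3
Reactants: 4 1-(2,4-dihydroxy-3-iodophenyl)ethanone
Product: 5 1-[2-hydroxy-3-iodo-4-(methoxymethoxy)phenyl]ethanone
Conditions: MOMCl (1.1 equiv), K2CO3 (1.5 equiv), acetone, 0 °C → rt
Reagents that add atoms: chloromethyl methyl ether (MOMCl), COCCl
Why: Selective O-alkylation; the 2-hydroxyl is chelated to the ketone and stays free, as the chalcone and flavanone steps require.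

Step 4
Reactants: 5 1-[2-hydroxy-3-iodo-4-(methoxymethoxy)phenyl]ethanone; 2 2,4-bis(methoxymethoxy)benzaldehyde
Product: 6 (E)-1-[2-hydroxy-3-iodo-4-(methoxymethoxy)phenyl]-3-[2,4-bis(methoxymethoxy)phenyl]prop-2-en-1-one
Conditions: KOH (aq., 5 equiv), EtOH, 0 °C → rt; then AcOH to pH 6
Reagents that add atoms: none
Why: Claisen–Schmidt condensation of the methyl ketone enolate with a non-enolisable aldehyde; dehydration gives the E-enone, and the acetals and the aryl iodide are inert to hydroxide.

Step 5
Reactants: 6 the 2′-hydroxychalcone of step 4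
Product: 7 rac-8-iodo-7-(methoxymethoxy)-2-[2,4-bis(methoxymethoxy)phenyl]chroman-4-one
Conditions: NaOAc (3 equiv), EtOH, reflux
Reagents that add atoms: none
Why: Intramolecular oxa-Michael addition of the phenoxide (6-endo-trig) under acetate buffering; the closure is an equilibrium, unreacted 6 is recycled, and the racemate is intended because the next step resolves it.

Step 6
Reactants: 7 rac-8-iodo-7-(methoxymethoxy)-2-[2,4-bis(methoxymethoxy)phenyl]chroman-4-one
Product: 8 (2S,4S)-8-iodo-7-(methoxymethoxy)-2-[2,4-bis(methoxymethoxy)phenyl]chroman-4-ol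
Conditions: RuCl[(S,S)-TsDPEN](p-cymene) (1 mol%), HCO2H/Et3N (5:2), EtOAc, rt, stopped near half conversion
Reagents that add atoms: none
Why: Asymmetric transfer hydrogenation run as a kinetic resolution: the (S,S)-catalyst should give the (4S)-carbinol and deliver hydride anti to the 2-aryl group, so only the (2S)-ketone is reduced quickly and the cis (2S,4S)-alcohol results with both flavan centres set. The untouched (2R)-ketone can be racemised with base through 6 and resubmitted.

Step 7
Reactants: 8 (2S,4S)-8-iodo-7-(methoxymethoxy)-2-[2,4-bis(methoxymethoxy)phenyl]chroman-4-ol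
Product: 9 Fl–I, (2S,4S)-4-(tert-butyldimethylsilyloxy)-8-iodo-7-(methoxymethoxy)-2-[2,4-bis(methoxymethoxy)phenyl]chroman
Conditions: TBSCl (1.5 equiv), imidazole (2.5 equiv), DMF, rt
Reagents that add atoms: tert-butyldimethylsilyl chloride (TBSCl), CC(C)(C)[Si](C)(C)Cl
Why: Silylation of the secondary benzylic alcohol; the masked ketone is now inert to hydride, enolate and organolithium reagents and C2 can no longer epimerise.

Step 8
Reactants: 9 Fl–I; 10 methyl acrylate
Product: 11 methyl (E)-3-Fl-prop-2-enoate
Conditions: Pd(OAc)2 (5 mol%), nBu4NCl (1 equiv), NaHCO3 (2.5 equiv), DMF, 80 °C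
Reagents that add atoms: none
Why: Heck reaction under ligand-free phase-transfer conditions, which suit hindered electron-rich aryl iodides; syn insertion and β-hydride elimination give the E-cinnamate.

Step 9
Reactants: 11 methyl (E)-3-Fl-prop-2-enoate
Product: 12 (E)-3-Fl-prop-2-en-1-ol
Conditions: iBu2AlH (2.5 equiv), CH2Cl2, −78 °C; aq. potassium sodium tartrate
Reagents that add atoms: none
Why: 1,2-Reduction of the enoate by the aluminium hydride at low temperature; silyl ether and acetals are untouched.

Step 10
Reactants: 12 (E)-3-Fl-prop-2-en-1-ol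
Product: 13 (E)-3-Fl-prop-2-enyl methyl carbonate
Conditions: ClCO2Me (1.5 equiv), pyridine (3 equiv), CH2Cl2, 0 °C
Reagents that add atoms: methyl chloroformate, COC(=O)Cl
Why: O-Acylation to the carbonate, the leaving group that releases its own base (methoxide) in the iridium step.

Step 11
Reactants: 13 (E)-3-Fl-prop-2-enyl methyl carbonate; 14 dimethyl malonate
Product: 15 dimethyl 2-[(1S)-1-Fl-prop-2-enyl]propanedioate
Conditions: [Ir(cod)Cl]2 (2 mol%), (Ra,R,R)-binaphthyl N,N-bis[1-(2-methoxyphenyl)ethyl]phosphoramidite (4 mol%), TBD (8 mol%), 14 (2 equiv), THF, rt → 50 °C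
Reagents that add atoms: none
Why: Iridium-catalysed asymmetric allylic alkylation under salt-free conditions: the cyclometalated iridium–phosphoramidite complex ionises the carbonate, the methoxide set free deprotonates 14, and attack at the substituted allyl terminus gives the branched product. The ligand enantiomer is the one expected to give (S)-branched malonates from aryl allyl carbonates, so the new centre (future C3) should be catalyst-controlled, and the ortho-methoxyaryl ligand is chosen for ortho-substituted arenes.

Step 12
Reactants: 15 dimethyl 2-[(1S)-1-Fl-prop-2-enyl]propanedioate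
Product: 16 methyl (3R)-3-Fl-pent-4-enoate
Conditions: NaCl (3 equiv), H2O (2 equiv), DMSO, 140 °C
Reagents that add atoms: none
Why: Krapcho dealkoxycarbonylation (chloride demethylation, loss of CO2, protonation); the neutral medium leaves the allylic centre, which is not α to an ester, and the protecting groups intact. The descriptor changes from S to R only because the priorities change.

Step 13
Reactants: 16 methyl (3R)-3-Fl-pent-4-enoate
Product: 17 (3R)-3-Fl-pent-4-enal
Conditions: iBu2AlH (1.1 equiv), CH2Cl2, −78 °C; MeOH, then aq. potassium sodium tartrate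
Reagents that add atoms: none
Why: Partial reduction of the ester through the aluminium hemiacetal that is stable at −78 °C; the stereocentre is β to the carbonyl and cannot epimerise.

Step 14
Reactants: 1 2,4-dihydroxybenzaldehyde
Product: 18 2-hydroxy-4-(methoxymethoxy)benzaldehyde
Conditions: MOMCl (1.05 equiv), K2CO3 (1.5 equiv), acetone, 0 °C → rt
Reagents that add atoms: chloromethyl methyl ether (MOMCl), COCCl
Why: Selective O-alkylation of the non-chelated 4-hydroxyl, as in step 3.

Step 15
Reactants: 18 2-hydroxy-4-(methoxymethoxy)benzaldehyde; 19 3-chloro-2-methylpropene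
Product: 21 rac-2-(1-hydroxy-3-methylbut-3-enyl)-5-(methoxymethoxy)phenol, via 2-methylallylmagnesium chloride 20 (not isolated)
Conditions: 19 (2.3 equiv), Mg, THF, 0 °C; then 18, THF, −78 → 0 °C; aq. NH4Cl
Reagents that add atoms: none
Why: Grignard addition; the first equivalent deprotonates the phenol and the second adds to the aldehyde. The racemic carbinol is sufficient because this centre becomes the sp2 methide carbon.

Step 16
Reactants: 21 rac-2-(1-hydroxy-3-methylbut-3-enyl)-5-(methoxymethoxy)phenol
Product: 22 rac-5-(methoxymethoxy)-2-[3-methyl-1-(4-methylphenylsulfonyl)but-3-enyl]phenol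
Conditions: p-TolSO2Na (1.5 equiv), HCO2H (3 equiv), CH2Cl2/H2O, 0 °C → rt
Reagents that add atoms: sodium 4-methylbenzenesulfinate, Cc1ccc(cc1)S(=O)[O-].[Na+]
Why: SN1-type substitution: the doubly oxygen-stabilised benzylic cation (protonated methide) is captured at sulfur by excess sulfinate. The sulfone is a storable methide precursor that is triggered by base instead of acid.

Step 17
Reactants: 17 (3R)-3-Fl-pent-4-enal; 22 rac-5-(methoxymethoxy)-2-[3-methyl-1-(4-methylphenylsulfonyl)but-3-enyl]phenol
Product: 24 (3R,4S)-7-(methoxymethoxy)-4-(2-methylprop-2-enyl)-3-[(1S)-1-Fl-prop-2-enyl]chroman-2-ol as anomeric mixture, via ortho-quinone methide 23 (not isolated)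
Conditions: (R)-2-[diphenyl(trimethylsilyloxy)methyl]pyrrolidine (20 mol%), 22 (1.5 equiv), Na2CO3 (2 equiv), CH2Cl2, 0 °C → rt
Reagents that add atoms: none
Why: Carbonate deprotonates the phenol of 22 and sulfinate is expelled, which releases 23 slowly, while 17 condenses with the amine to the E-enamine. The enamine carbon (future C4) adds to the methide carbon (future C5) with rearomatisation as driving force, and the phenoxide then adds to the iminium carbon in a 6-exo-trig closure to an N,O-aminal that hydrolyses to the lactol and frees the amine. The closest known reaction type is the aminocatalytic formal [4+2] annulation of aldehydes with ortho-quinone methides generated in situ, which gives trans-3,4-disubstituted chroman-2-ols. C4 is controlled by the catalyst: the diaryl(silyloxy)methyl group blocks one enamine face, and the (R)-enantiomer exposes the face that gives the 4R centre (3R in chroman numbering), the opposite of the sense the (S)-catalyst gives in aldehyde α-functionalisations. C5 follows from the relative topicity, because the E-configured methide approaches with its side chain turned away from the enamine substituent and gives the trans pair; the lactol α-carbon can also settle to trans through the open aldehyde. The anomeric centre forms as a mixture and is removed in the next step. The step needs capture of 23 faster than its tautomerisation to the conjugated diene, which the slow base release, the excess of 22 and the para oxygen that stabilises 23 should secure. It also needs catalyst control over the resident C3 centre of 17, which sits one atom away from the reacting carbon and bears the bulky aryl that may reinforce or oppose the catalyst.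

Step 18
Reactants: 24 the chroman-2-ol of step 17
Product: 25 (3R,4S)-7-(methoxymethoxy)-4-(2-methylprop-2-enyl)-3-[(1S)-1-Fl-prop-2-enyl]chroman-2-one
Conditions: nPr4N[RuO4] (5 mol%), NMO (1.5 equiv), 4 Å MS, CH2Cl2, rt
Reagents that add atoms: none
Why: Ley–Griffith oxidation of a lactol to the lactone under neutral conditions, which spare the benzylic silyl ether and the acetals; the α-centre is already in its stable trans arrangement.

Step 19
Reactants: 25 the dihydrocoumarin of step 18
Product: 26 (6aR,7S,10aS)-3-(methoxymethoxy)-9-methyl-7-Fl-6a,7,10,10a-tetrahydrobenzo[c]chromen-6-one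
Conditions: second-generation Grubbs catalyst (H2IMes)(PCy3)Cl2Ru=CHPh (5 mol%), CH2Cl2, 40 °C
Reagents that add atoms: none
Why: Ring-closing metathesis of the vinyl and methallyl arms to the trisubstituted C1=C2 alkene in a trans-fused six-membered ring, driven by loss of ethene; no stereocentre is touched.

Step 20
Reactants: 27 4-bromobenzene-1,3-diol
Product: 28 1-bromo-2,4-bis(methoxymethoxy)benzene
Conditions: NaH (2.4 equiv), MOMCl (2.4 equiv), DMF, 0 °C → rt
Reagents that add atoms: chloromethyl methyl ether (MOMCl), COCCl
Why: Double O-alkylation; the acetals later direct the metalation and protect the phenols from the organolithium step.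

Step 21
Reactants: 28 1-bromo-2,4-bis(methoxymethoxy)benzene; 29 1-bromo-3-methylbut-2-ene
Product: 31 1-bromo-2,4-bis(methoxymethoxy)-3-(3-methylbut-2-enyl)benzene, via [3-bromo-2,6-bis(methoxymethoxy)phenyl]lithium 30 (not isolated)
Conditions: LiN(iPr)2 (1.1 equiv), THF, −78 °C; then CuI (10 mol%), 29 (1.3 equiv), −78 °C → rt
Reagents that add atoms: none
Why: Directed ortho-metalation at the carbon between the two acetal oxygens, the most acidic site, with an amide base that does not exchange the bromine; copper-catalysed SN2 allylation then installs the prenyl group.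

Step 22
Reactants: 31 1-bromo-2,4-bis(methoxymethoxy)-3-(3-methylbut-2-enyl)benzene; 26 the tricyclic lactone of step 19
Product: 33 [2,4-bis(methoxymethoxy)-3-(3-methylbut-2-enyl)phenyl]{(1R,2S,6S)-2-Fl-6-[2-hydroxy-4-(methoxymethoxy)phenyl]-4-methylcyclohex-3-en-1-yl}methanone, via [2,4-bis(methoxymethoxy)-3-(3-methylbut-2-enyl)phenyl]lithium 32 (not isolated)
Conditions: 31 (1.3 equiv), n-BuLi (1.25 equiv), THF, −78 °C; solution of 32 added to 26, THF, −78 → −40 °C; aq. NH4Cl
Reagents that add atoms: none
Why: Bromine–lithium exchange, then nucleophilic acyl substitution at the aryl lactone; the tetrahedral adduct collapses to the ketone and a lithium phenoxide. Inverse addition at low temperature and the hindrance of the α-branched ortho-alkoxyaryl ketone should prevent a second addition; C3, C4 and C5 are untouched (3S,4R,5S).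

Step 23
Reactants: 33 the silyl-protected ketone of step 22
Product: 34 [2,4-bis(methoxymethoxy)-3-(3-methylbut-2-enyl)phenyl]{(1R,2S,6S)-2-[(2S,4S)-4-hydroxy-7-(methoxymethoxy)-2-[2,4-bis(methoxymethoxy)phenyl]chroman-8-yl]-6-[2-hydroxy-4-(methoxymethoxy)phenyl]-4-methylcyclohex-3-en-1-yl}methanone
Conditions: Bu4NF (1.5 equiv), AcOH (1.5 equiv), THF, 0 °C → rt
Reagents that add atoms: none
Why: Fluoride desilylation; the acetic acid buffer keeps the medium from enolising the C4 ketone.

Step 24
Reactants: 34 the flavan-4-ol of step 23
Product: 35 [2,4-bis(methoxymethoxy)-3-(3-methylbut-2-enyl)phenyl]{(1R,2S,6S)-6-[2-hydroxy-4-(methoxymethoxy)phenyl]-2-[(2S)-7-(methoxymethoxy)-2-[2,4-bis(methoxymethoxy)phenyl]-4-oxochroman-8-yl]-4-methylcyclohex-3-en-1-yl}methanone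
Conditions: MnO2 (activated, 15 equiv), CH2Cl2, rt
Reagents that add atoms: none
Why: Heterogeneous MnO2 oxidation, selective for the benzylic carbinol activated by the para and ortho ring oxygens; the neutral medium restores the flavanone without touching C2, and the one free phenol is a resorcinol-type ring that cannot form a quinone.

Step 25
Reactants: 35 the hexa-MOM ether of step 24
Product: 36 [2,4-dihydroxy-3-(3-methylbut-2-enyl)phenyl]{(1R,2S,6S)-6-(2,4-dihydroxyphenyl)-2-[(2S)-2-(2,4-dihydroxyphenyl)-7-hydroxy-4-oxochroman-8-yl]-4-methylcyclohex-3-en-1-yl}methanone (CNP0157992.1)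
Conditions: HCl (3 M aq.)/MeOH 1:5, 40 °C, monitored and stopped at full conversion
Reagents that add atoms: none
Why: Acid-catalysed acetal methanolysis of the six aryl MOM ethers; flavanones keep their configuration in acid, and mild temperature is chosen to outrun prenyl cyclisation and ketalisation.

## Compound list

1 | 2,4-dihydroxybenzaldehyde | O=Cc1ccc(O)cc1O | starting material
2 | 2,4-bis(methoxymethoxy)benzaldehyde | COCOc1ccc(C=O)c(OCOC)c1 | intermediate
3 | 2,4-dihydroxyacetophenone | CC(=O)c1ccc(O)cc1O | starting material
4 | 1-(2,4-dihydroxy-3-iodophenyl)ethanone | CC(=O)c1ccc(O)c(I)c1O | intermediate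
5 | 1-[2-hydroxy-3-iodo-4-(methoxymethoxy)phenyl]ethanone | CC(=O)c1ccc(OCOC)c(I)c1O | intermediate
6 | (E)-1-[2-hydroxy-3-iodo-4-(methoxymethoxy)phenyl]-3-[2,4-bis(methoxymethoxy)phenyl]prop-2-en-1-one | O=C(/C=C/c1ccc(OCOC)cc1OCOC)c1ccc(OCOC)c(I)c1O | intermediate
7 | rac-8-iodo-7-(methoxymethoxy)-2-[2,4-bis(methoxymethoxy)phenyl]chroman-4-one | O=C1CC(c2ccc(OCOC)cc2OCOC)Oc2c(I)c(OCOC)ccc12 | intermediate
8 | (2S,4S)-8-iodo-7-(methoxymethoxy)-2-[2,4-bis(methoxymethoxy)phenyl]chroman-4-ol | Ic1c(OCOC)ccc2c1O[C@H](c1ccc(OCOC)cc1OCOC)C[C@@H]2O | intermediate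
9 | (2S,4S)-4-(tert-butyldimethylsilyloxy)-8-iodo-7-(methoxymethoxy)-2-[2,4-bis(methoxymethoxy)phenyl]chroman (Fl–I) | Ic1c(OCOC)ccc2c1O[C@H](c1ccc(OCOC)cc1OCOC)C[C@@H]2O[Si](C)(C)C(C)(C)C | intermediate
10 | methyl acrylate | C=CC(=O)OC | starting material
11 | methyl (E)-3-Fl-prop-2-enoate | COC(=O)/C=C/c1c(OCOC)ccc2c1O[C@H](c1ccc(OCOC)cc1OCOC)C[C@@H]2O[Si](C)(C)C(C)(C)C | intermediate
12 | (E)-3-Fl-prop-2-en-1-ol | OC/C=C/c1c(OCOC)ccc2c1O[C@H](c1ccc(OCOC)cc1OCOC)C[C@@H]2O[Si](C)(C)C(C)(C)C | intermediate
13 | (E)-3-Fl-prop-2-enyl methyl carbonate | COC(=O)OC/C=C/c1c(OCOC)ccc2c1O[C@H](c1ccc(OCOC)cc1OCOC)C[C@@H]2O[Si](C)(C)C(C)(C)C | intermediate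
14 | dimethyl malonate | COC(=O)CC(=O)OC | starting material
15 | dimethyl 2-[(1S)-1-Fl-prop-2-enyl]propanedioate | COC(=O)C(C(=O)OC)[C@@H](c1c(OCOC)ccc2c1O[C@H](c1ccc(OCOC)cc1OCOC)C[C@@H]2O[Si](C)(C)C(C)(C)C)C=C | intermediate
16 | methyl (3R)-3-Fl-pent-4-enoate | COC(=O)C[C@@H](c1c(OCOC)ccc2c1O[C@H](c1ccc(OCOC)cc1OCOC)C[C@@H]2O[Si](C)(C)C(C)(C)C)C=C | intermediate
17 | (3R)-3-Fl-pent-4-enal | O=CC[C@@H](c1c(OCOC)ccc2c1O[C@H](c1ccc(OCOC)cc1OCOC)C[C@@H]2O[Si](C)(C)C(C)(C)C)C=C | intermediate
18 | 2-hydroxy-4-(methoxymethoxy)benzaldehyde | O=Cc1ccc(OCOC)cc1O | intermediate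
19 | 3-chloro-2-methylpropene | C=C(C)CCl | starting material
20 | 2-methylallylmagnesium chloride | C=C(C)C[Mg]Cl | intermediate
21 | rac-2-(1-hydroxy-3-methylbut-3-enyl)-5-(methoxymethoxy)phenol | Oc1cc(OCOC)ccc1C(O)CC(C)=C | intermediate
22 | rac-5-(methoxymethoxy)-2-[3-methyl-1-(4-methylphenylsulfonyl)but-3-enyl]phenol | Cc1ccc(cc1)S(=O)(=O)C(CC(C)=C)c1ccc(OCOC)cc1O | intermediate
23 | (E)-3-(methoxymethoxy)-6-(3-methylbut-3-enylidene)cyclohexa-2,4-dien-1-one | C=C(C)C/C=C1\C=CC(OCOC)=CC1=O | intermediate
24 | (3R,4S)-7-(methoxymethoxy)-4-(2-methylprop-2-enyl)-3-[(1S)-1-Fl-prop-2-enyl]chroman-2-ol, anomeric mixture | OC1Oc2cc(OCOC)ccc2[C@@H](CC(C)=C)[C@@H]1[C@@H](c1c(OCOC)ccc2c1O[C@H](c1ccc(OCOC)cc1OCOC)C[C@@H]2O[Si](C)(C)C(C)(C)C)C=C | intermediate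
25 | (3R,4S)-7-(methoxymethoxy)-4-(2-methylprop-2-enyl)-3-[(1S)-1-Fl-prop-2-enyl]chroman-2-one | O=C1Oc2cc(OCOC)ccc2[C@@H](CC(C)=C)[C@@H]1[C@@H](c1c(OCOC)ccc2c1O[C@H](c1ccc(OCOC)cc1OCOC)C[C@@H]2O[Si](C)(C)C(C)(C)C)C=C | intermediate
26 | (6aR,7S,10aS)-3-(methoxymethoxy)-9-methyl-7-Fl-6a,7,10,10a-tetrahydrobenzo[c]chromen-6-one | O=C1Oc2cc(OCOC)ccc2[C@H]3CC(C)=C[C@H](c4c(OCOC)ccc5c4O[C@H](c4ccc(OCOC)cc4OCOC)C[C@@H]5O[Si](C)(C)C(C)(C)C)[C@H]13 | intermediate
27 | 4-bromobenzene-1,3-diol | Oc1ccc(Br)c(O)c1 | starting material
28 | 1-bromo-2,4-bis(methoxymethoxy)benzene | COCOc1ccc(Br)c(OCOC)c1 | intermediate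
29 | 1-bromo-3-methylbut-2-ene | CC(C)=CCBr | starting material
30 | [3-bromo-2,6-bis(methoxymethoxy)phenyl]lithium | [Li]c1c(OCOC)ccc(Br)c1OCOC | intermediate
31 | 1-bromo-2,4-bis(methoxymethoxy)-3-(3-methylbut-2-enyl)benzene | CC(C)=CCc1c(OCOC)ccc(Br)c1OCOC | intermediate
32 | [2,4-bis(methoxymethoxy)-3-(3-methylbut-2-enyl)phenyl]lithium | [Li]c1ccc(OCOC)c(CC=C(C)C)c1OCOC | intermediate
33 | [2,4-bis(methoxymethoxy)-3-(3-methylbut-2-enyl)phenyl]{(1R,2S,6S)-2-Fl-6-[2-hydroxy-4-(methoxymethoxy)phenyl]-4-methylcyclohex-3-en-1-yl}methanone | CC(C)=CCc1c(OCOC)ccc(C(=O)[C@H]2[C@@H](c4c(OCOC)ccc5c4O[C@H](c4ccc(OCOC)cc4OCOC)C[C@@H]5O[Si](C)(C)C(C)(C)C)C=C(C)C[C@@H]2c2ccc(OCOC)cc2O)c1OCOC | intermediate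
34 | analogue of 33 with the free (2S,4S)-flavan-4-ol | CC(C)=CCc1c(OCOC)ccc(C(=O)[C@H]2[C@@H](c4c(OCOC)ccc5c4O[C@H](c4ccc(OCOC)cc4OCOC)C[C@@H]5O)C=C(C)C[C@@H]2c2ccc(OCOC)cc2O)c1OCOC | intermediate
35 | hexa-MOM ether of the target with the (2S)-flavanone restored and the C5-ring 2-hydroxyl free | CC(C)=CCc1c(OCOC)ccc(C(=O)[C@H]2[C@@H](c4c(OCOC)ccc5c4O[C@H](c4ccc(OCOC)cc4OCOC)CC5=O)C=C(C)C[C@@H]2c2ccc(OCOC)cc2O)c1OCOC | intermediate
36 | [2,4-dihydroxy-3-(3-methylbut-2-enyl)phenyl]{(1R,2S,6S)-6-(2,4-dihydroxyphenyl)-2-[(2S)-2-(2,4-dihydroxyphenyl)-7-hydroxy-4-oxochroman-8-yl]-4-methylcyclohex-3-en-1-yl}methanone | CC(C)=CCc1c(O)ccc(C(=O)[C@H]2[C@@H](c3c(O)ccc4c3O[C@H](c3ccc(O)cc3O)CC4=O)C=C(C)C[C@@H]2c2ccc(O)cc2O)c1O | target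

## Step count and least certain steps

Total: 25 steps. Longest linear sequence: 19 steps (3 → 36 through steps 2–13, 17–19 and 22–25). The side branches are step 1, steps 14–16 and steps 20–21.

Step 17 (key step). Three processes can fail.
- Loss of the methide by tautomerisation to the conjugated diene or by oligomerisation before the hindered enamine captures it.
- Slow enamine formation from the β-branched aldehyde.
- Poor facial selectivity if the resident C3 centre opposes the catalyst, with erosion of the diastereomer ratio through epimerisation at the lactol α-carbon.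

Fallback: set out from ester 16 and sulfone 22. The lithium enolate of 16 (LiN(SiMe3)2, THF, −78 °C) is combined with the lithium phenoxide of 22 (one further equivalent of the same base), which releases 23 on warming to −20 °C. Conjugate addition should give the phenolic ester adduct methyl (2R,3S)-3-Fl-2-{(1S)-1-[2-hydroxy-4-(methoxymethoxy)phenyl]-3-methylbut-3-enyl}pent-4-enoate F1. F1 closes to the lactone on warming with catalytic pyridinium p-toluenesulfonate in toluene and returns to the route at 25. Stereocontrol then rests on the substrate, and the diastereomers would be separated at the lactone stage.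

Step 11. The ionisation and the attack take place at an allyl terminus bonded to a 2,6-dioxygenated arene. Slow turnover, a shift toward the linear isomer (the twisted arene stabilises the branched transition state less), or mismatched double diastereoselection are the likely failures.

Fallback: set out from cinnamate 11.
- Saponification (LiOH, THF/MeOH/H2O) gives (E)-3-Fl-prop-2-enoic acid F2.
- The mixed pivalic anhydride (tBuCOCl, Et3N) is coupled with lithiated (S)-4-phenyloxazolidin-2-one to give (4S)-3-[(E)-3-Fl-prop-2-enoyl]-4-phenyl-1,3-oxazolidin-2-one F3.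
- Copper-mediated conjugate addition (CH2=CHMgBr, CuBr·SMe2, THF, −40 °C) to the magnesium-chelated imide, anti to the phenyl group, should give (4S)-3-[(3R)-3-Fl-pent-4-enoyl]-4-phenyl-1,3-oxazolidin-2-one F4.
- Methanolysis (NaOMe, MeOH, 0 °C) releases the auxiliary and returns to the route at 16.

Step 16. Ionisation of the very electron-rich carbinol under acid may be followed by loss of a proton to the conjugated diene, by oligomerisation, or by partial loss of the MOM group, instead of capture by sulfinate.

Fallback: set out from aldehyde 18, so that the acid-sensitive methallyl carbinol is never formed.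
- NaBH4 (MeOH, 0 °C) gives 2-(hydroxymethyl)-5-(methoxymethoxy)phenol F5.
- The same sulfinate substitution, now through a methide that cannot tautomerise, gives 5-(methoxymethoxy)-2-[(4-methylphenylsulfonyl)methyl]phenol F6.
- The dianion of F6 (LiN(iPr)2, 2.1 equiv, THF, −78 °C) is alkylated at the α-sulfonyl carbon with 19, quenched cold, and returns to the route at 22.

Step 22. A second addition of 32 to the liberated ketone, or deprotonation at C4 of the lactone or of the ketone (ketene formation, epimerisation), may compete with the single acyl transfer because both partners are hindered.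

Fallback: set out from lactone 26.
- Reduction (iBu2AlH, CH2Cl2, −78 °C) gives the lactol (6aR,7S,10aS)-3-(methoxymethoxy)-9-methyl-7-Fl-6a,7,10,10a-tetrahydro-6H-benzo[c]chromen-6-ol F7.
- Its open phenoxide–aldehyde form takes up 32 (2.2 equiv) once only, giving the carbinol [2,4-bis(methoxymethoxy)-3-(3-methylbut-2-enyl)phenyl]{(1R,2S,6S)-2-Fl-6-[2-hydroxy-4-(methoxymethoxy)phenyl]-4-methylcyclohex-3-en-1-yl}methanol F8 as a mixture at the carbinol carbon.
- Buffered Bu4NF gives the corresponding flavan-4-ol triol F9.
- MnO2 oxidises both activated benzylic carbinols in one operation and returns to the route at 35.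

Step 25. Under protic acid the prenyl group may close onto a neighbouring phenol to a dimethylchroman, and the C4 ketone may ketalise with the ortho-hydroxyaryl groups on C3 and C5 or cyclodehydrate with the C5-ring phenol, once those phenols are free.

Fallback: set out from 35 and exchange the acetals under aprotic conditions. Me3SiOTf and 2,2′-bipyridyl (CH2Cl2, 0 °C) should convert the aryl MOM ethers and the free phenol into the heptakis(trimethylsilyl) ether of the target F10. The silyl ethers are then cleaved by neutral aqueous methanol at rt, returning to the route at 36.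

## Further compounds

F1 | step 17 | methyl (2R,3S)-3-Fl-2-{(1S)-1-[2-hydroxy-4-(methoxymethoxy)phenyl]-3-methylbut-3-enyl}pent-4-enoate | COC(=O)[C@H]([C@H](CC(C)=C)c1ccc(OCOC)cc1O)[C@@H](c1c(OCOC)ccc2c1O[C@H](c1ccc(OCOC)cc1OCOC)C[C@@H]2O[Si](C)(C)C(C)(C)C)C=C
F2 | step 11 | (E)-3-Fl-prop-2-enoic acid | OC(=O)/C=C/c1c(OCOC)ccc2c1O[C@H](c1ccc(OCOC)cc1OCOC)C[C@@H]2O[Si](C)(C)C(C)(C)C
F3 | step 11 | (4S)-3-[(E)-3-Fl-prop-2-enoyl]-4-phenyl-1,3-oxazolidin-2-one | O=C(/C=C/c1c(OCOC)ccc2c1O[C@H](c1ccc(OCOC)cc1OCOC)C[C@@H]2O[Si](C)(C)C(C)(C)C)N1[C@@H](c2ccccc2)COC1=O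
F4 | step 11 | (4S)-3-[(3R)-3-Fl-pent-4-enoyl]-4-phenyl-1,3-oxazolidin-2-one | O=C(C[C@@H](c1c(OCOC)ccc2c1O[C@H](c1ccc(OCOC)cc1OCOC)C[C@@H]2O[Si](C)(C)C(C)(C)C)C=C)N1[C@@H](c2ccccc2)COC1=O
F5 | step 16 | 2-(hydroxymethyl)-5-(methoxymethoxy)phenol | OCc1ccc(OCOC)cc1O
F6 | step 16 | 5-(methoxymethoxy)-2-[(4-methylphenylsulfonyl)methyl]phenol | Cc1ccc(cc1)S(=O)(=O)Cc1ccc(OCOC)cc1O
F7 | step 22 | (6aR,7S,10aS)-3-(methoxymethoxy)-9-methyl-7-Fl-6a,7,10,10a-tetrahydro-6H-benzo[c]chromen-6-ol, anomeric mixture | OC1Oc2cc(OCOC)ccc2[C@H]3CC(C)=C[C@H](c4c(OCOC)ccc5c4O[C@H](c4ccc(OCOC)cc4OCOC)C[C@@H]5O[Si](C)(C)C(C)(C)C)[C@H]13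
F8 | step 22 | [2,4-bis(methoxymethoxy)-3-(3-methylbut-2-enyl)phenyl]{(1R,2S,6S)-2-Fl-6-[2-hydroxy-4-(methoxymethoxy)phenyl]-4-methylcyclohex-3-en-1-yl}methanol, mixture at the carbinol carbon | CC(C)=CCc1c(OCOC)ccc(C(O)[C@H]2[C@@H](c4c(OCOC)ccc5c4O[C@H](c4ccc(OCOC)cc4OCOC)C[C@@H]5O[Si](C)(C)C(C)(C)C)C=C(C)C[C@@H]2c2ccc(OCOC)cc2O)c1OCOC
F9 | step 22 | analogue of F8 with the free (2S,4S)-flavan-4-ol | CC(C)=CCc1c(OCOC)ccc(C(O)[C@H]2[C@@H](c4c(OCOC)ccc5c4O[C@H](c4ccc(OCOC)cc4OCOC)C[C@@H]5O)C=C(C)C[C@@H]2c2ccc(OCOC)cc2O)c1OCOC
F10 | step 25 | heptakis(trimethylsilyl) ether of 36 | CC(C)=CCc1c(O[Si](C)(C)C)ccc(C(=O)[C@H]2[C@@H](c3c(O[Si](C)(C)C)ccc4c3O[C@H](c3ccc(O[Si](C)(C)C)cc3O[Si](C)(C)C)CC4=O)C=C(C)C[C@@H]2c2ccc(O[Si](C)(C)C)cc2O[Si](C)(C)C)c1O[Si](C)(C)C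
A1 | alternative 1 | endo 8-[2,4-bis(methoxymethoxy)phenyl]-1-methyl-5-(flavanon-8-yl)-2-oxabicyclo[2.2.2]oct-5-en-3-one | O=C1O[C@]2(C)C=C(c3c(OCOC)ccc4c3O[C@H](c3ccc(OCOC)cc3OCOC)CC4=O)[C@H]1[C@@H](c1ccc(OCOC)cc1OCOC)C2
A2 | alternative 1 | 6-methyl-4-[(2S)-7-(methoxymethoxy)-2-[2,4-bis(methoxymethoxy)phenyl]-4-oxochroman-8-yl]pyran-2-one | Cc1cc(-c2c(OCOC)ccc3c2O[C@H](c2ccc(OCOC)cc2OCOC)CC3=O)cc(=O)o1
A3 | alternative 1 | 2,4-bis(methoxymethoxy)styrene | C=Cc1ccc(OCOC)cc1OCOC
A4 | alternative 2 | 3-Fl-5-[2,4-bis(methoxymethoxy)phenyl]-1-methylcyclohexene-4-carboxylic acid, 3,4-cis and 4,5-trans | OC(=O)[C@H]1[C@@H](c2c(OCOC)ccc3c2O[C@H](c2ccc(OCOC)cc2OCOC)C[C@@H]3O[Si](C)(C)C(C)(C)C)C=C(C)C[C@@H]1c1ccc(OCOC)cc1OCOC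
A5 | alternative 2 | 4-[2,4-bis(methoxymethoxy)phenyl]-6-methyl-6-[(E)-2-Fl-ethenyl]tetrahydropyran-2-one, aryl and styryl cis | O=C1C[C@@H](c2ccc(OCOC)cc2OCOC)C[C@@](C)(/C=C/c2c(OCOC)ccc3c2O[C@H](c2ccc(OCOC)cc2OCOC)C[C@@H]3O[Si](C)(C)C(C)(C)C)O1
A6 | alternative 3 | hexa-MOM ether of the target with the (2S)-flavanone closed and the chelated aroyl 2-hydroxyl free | O=C(c1ccc(OCOC)c(CC=C(C)C)c1O)[C@H]1[C@@H](c2c(OCOC)ccc3c2O[C@H](c2ccc(OCOC)cc2OCOC)CC3=O)C=C(C)C[C@@H]1c1ccc(OCOC)cc1OCOC
A7 | alternative 3 | open 2′-hydroxychalcone precursor of A6 | O=C(c1ccc(OCOC)c(CC=C(C)C)c1O)[C@H]1[C@@H](c2c(OCOC)ccc(C(=O)/C=C/c3ccc(OCOC)cc3OCOC)c2O)C=C(C)C[C@@H]1c1ccc(OCOC)cc1OCOC
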